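## The problem

The target 14 is a flavone, 2-(3,5-dihydroxy-4-methoxyphenyl)-7-hydroxy-5,8-dimethoxy-4H-chromen-4-one, with no stereocenter; the difficulty lies entirely in its oxygen pattern. Ring A is substituted at every position but C6: C5 and C8 carry methyl ethers, C7 a free hydroxyl, and C4a and C8a are the fusion atoms to the pyranone ring C. Ring B repeats the problem on a smaller scale, with a methyl ether at C4' between two free hydroxyls. Six oxygens must therefore be told apart, and this cannot safely be done at the end: the 5-methoxy group peri to the C4 carbonyl is the methyl ether most easily lost to Lewis acids or HI, and the 7-hydroxyl is the most acidic phenol. Each oxygen should thus enter in its final state or under a benzyl group that one mild hydrogenolysis removes, and the C2=C3 bond of ring C must survive that last step. The C8 oxygen is the awkward one, because it lies outside the phloroglucinol pattern that acetate-derived ring A building blocks supply. The structure nevertheless offers a way in: C4, C5 and C7 carry oxygen on alternate carbons with the C5 oxygen methylated, exactly as in a 4-methoxy-2-pyranone whose lactone carbonyl is C7 and whose ring oxygen becomes the C4 ketone oxygen. C8 with its methoxy group and C8a with its oxygen are the two carbons of a methoxyacetate unit, so joining the pieces at C7–C8 and C4a–C8a would build ring A with every substituent in place.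

## Retrosynthesis

**From 14 to 13.** The last cut removes the two benzyl groups from the ring B oxygens at C3' and C5'. Benzyl is preferred to acetal or silyl protection because these phenols must pass through Mg(OMe)2, a lithium enolate and hot DMSO/iodine, and because its removal needs no acid or Lewis acid that would endanger the 5-methoxy group. Flavone 13 differs from 14 only in these groups. The forward step must cleave two aryl benzyl ethers and leave C2=C3 alone.

**From 13 to 11.** Cutting O1–C2 and returning C2=C3 to an enone alkene gives the 2'-hydroxychalcone 11, whose free hydroxyls sit on C8a and C7 (flavone numbering). A 1,3-diketone precursor would close ring C equally well, but it brings an acidic methylene and an extra acylation and rearrangement sequence. In 11 only the C8a hydroxyl is ortho to the ketone, the other ortho position being the C5 methyl ether, so ring closure has one course. The forward reaction is an oxidative cyclization that passes through flavanone 12.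

**From 11 to 7 and 8.** Ring A is cut at C7–C8 and C4a–C8a. The neighbouring cut at C4–C4a (acylation of a tetraoxygenated benzene) would leave the differentiated arene itself to be made, which is the real problem. The chosen cut gives styrylpyranone 7, which holds C4 to C7, the styryl bridge and ring B, and commercial methyl methoxyacetate 8, which supplies C8 and C8a. In the forward direction the lithium enolate 9 must add 1,2 to the lactone carbonyl of 7, the ring must open to chain 10, and 10 must close by Claisen condensation and aromatize.

**From 7 to 4 and 5.** The styryl double bond (future C2=C3) is cut to aldehyde 4 and commercial 4-methoxy-6-methyl-2H-pyran-2-one 5. An olefination would need a functionalized pyranone made in two extra steps; the vinylogous aldol condensation uses 5 as bought, through adduct 6. The forward reaction must deprotonate only the ring methyl group and give the E alkene.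

**From 4 to 1.** Aldehyde 4 comes from commercial methyl 3,5-dihydroxy-4-methoxybenzoate 1, which already has the ring B pattern, by benzylation to 2, reduction to alcohol 3 and benzylic oxidation. No carbon–carbon bond is made, and all three steps are routine.

## Roads not taken

Alternative 1: Ring C and the ring A–ring C junction would be cut at O1–C8a, C4–C4a and O1–C2, leading back to an aryne and an arylpropiolic acid. In the forward sense CsF would convert silyl triflate A2 into aryne A3, the carboxylate of propiolic acid A4 would add to the aryne carbon remote from the methoxy group (C8a), the aryl anion at C4a would take over the acyl group, and the phenoxide would close ring C onto the ynone to give flavone A1. The merits are high convergence, a regiochemistry steered by the methoxy group next to the aryne, and a flavone at the right oxidation level with no chalcone or dehydrogenation. Aryne insertion into carboxylic acid C–O bonds is an established reaction class, so in precedent this road is better than the chosen one. Its weakness for this target is that A1 has no oxygen at C8: an aryne flanked by alkoxy groups on both sides would lose its regiocontrol, so the C8 methoxy group must be added after ring formation. That means unmasking the 7-hydroxyl, halogenating or oxidizing C8 in competition with C6, and methylating, before the ring B groups are removed. A2 and A4 each need several steps, so the total is roughly twice that of the chosen plan. The chosen plan sets against the better precedent of Alternative 1 the fact that C8 is oxygenated and methylated from the start and that its two partners are one purchased ester and a four-step pyranone.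

Alternative 2: Ring A would be cut at C4a–C5 and traced to the 4-hydroxycyclobutenone A6, in which a four-membered ring carrying the C7 benzyloxy group is attached to C8a of a 2-aryl-4-silyloxy-dihydropyran. Heating A6 in toluene or xylene should cause four-electron ring opening and six-electron ring closure onto the enol ether double bond, and tautomerization would give the hydroquinone A5. The rearrangement is reliable thermal chemistry with fully dictated regiochemistry, and it delivers the C5 and C8 oxygens as two free hydroxyls beside a benzylated C7 oxygen, which is exactly the differentiation the target needs. In the predictability of the ring-forming step it is clearly better than the chosen plan. Its weak points lie around that step. A5 is an electron-rich hydroquinone that oxidizes easily to the quinone, and ring C is at the chromane level. After double methylation, the silyl group must be removed, C4 oxidized, C2–C3 dehydrogenated and three benzyl groups cleaved. The C2 and C4 centres also create diastereomer mixtures that are carried along only to be erased. A6 in turn requires a metallated dihydropyran and a monoalkoxycyclobutenedione, each made in several steps. The chosen plan sets against the safer key step of Alternative 2 a route about half as long, with ring C at the correct oxidation level and no stereoisomers to carry.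

Alternative 3: Ring A would be cut at C8–C8a and C4a–C5, leading to bromodihydropyranone A8 (from aldehyde 4 by hetero-cycloaddition and bromination) and the oxygenated diene A9. The nucleophilic terminus of A9 would bond to the beta carbon of the bromo-enone (C8a) and the ketene acetal carbon to the alpha carbon (C4a), thermally or with Me3SiOSO2CF3. Loss of HBr, methanol and the silyl group would then give flavanone A7, which is the same compound as the transient 12 of the chosen route. This road is convergent, its regiochemistry follows from the polarity of both partners, and A7 is two steps from 14, so in length it is about equal to the chosen plan. It also has a closer analogy in cycloadditions of ketene acetal dienes with halogenated enones and quinones. The weak points are the partners. The double bond of A8 is a vinylogous ester and therefore an electron-rich, sluggish dienophile. A9 is a hydrolytically labile tetraoxygenated diene of uncertain geometry. A silyl triflate could stop the reaction at the conjugate addition stage or open the dihydropyranone at its benzylic C2–O bond. The chosen plan sets against this a crystalline, stable pyranone and a purchased ester, and a second bond formation that is intramolecular and driven by aromatization.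

Key step: step 5

Assumption: ring positions are given in flavone numbering throughout, also for the acyclic and pyranone precursors, and compounds 1, 5 and 8 and solutions of Mg(OMe)2 in MeOH and LiN(iPr)2 in THF are taken as purchased.

## Route

Step 1
Reactants: 1 methyl 3,5-dihydroxy-4-methoxybenzoate
Product: 2 methyl 3,5-bis(benzyloxy)-4-methoxybenzoate
Conditions: BnBr (2.4 equiv), K2CO3, DMF, 60 °C
Reagents that add atoms: benzyl bromide, BrCc1ccccc1
Why: Williamson ether synthesis on two equivalent, unhindered phenols; the ester and the methyl ether are inert to K2CO3 in DMF.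

Step 2
Reactants: 2 methyl 3,5-bis(benzyloxy)-4-methoxybenzoate
Product: 3 [3,5-bis(benzyloxy)-4-methoxyphenyl]methanol
Conditions: LiAlH4, THF, 0 °C to rt; H2O
Reagents that add atoms: none
Why: Hydride reduction of an aryl ester to the benzylic alcohol; aryl benzyl and methyl ethers do not react with LiAlH4.

Step 3
Reactants: 3 [3,5-bis(benzyloxy)-4-methoxyphenyl]methanol
Product: 4 3,5-bis(benzyloxy)-4-methoxybenzaldehyde
Conditions: activated MnO2 (excess), CH2Cl2, rt
Reagents that add atoms: none
Why: Selective heterogeneous oxidation of a benzylic alcohol, which stops at the aldehyde and leaves the ethers untouched.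

Step 4
Reactants: 4 3,5-bis(benzyloxy)-4-methoxybenzaldehyde; 5 4-methoxy-6-methyl-2H-pyran-2-one
Product: 7 (E)-6-[2-(3,5-bis(benzyloxy)-4-methoxyphenyl)ethenyl]-4-methoxy-2H-pyran-2-one, via aldol adduct 6 (not isolated)
Conditions: Mg(OMe)2, MeOH, reflux; then 1 M HCl
Reagents that add atoms: none
Why: Vinylogous aldol condensation, the classical entry to 6-styryl-4-methoxy-2-pyranones: the ring methyl group of 5 is deprotonated as a magnesium-bound dienolate, adds to the non-enolizable aldehyde 4, and adduct 6 loses water by E1cB elimination. The conjugated E alkene is the thermodynamic product and the only one expected.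

Step 5
Reactants: 7 (E)-6-[2-(3,5-bis(benzyloxy)-4-methoxyphenyl)ethenyl]-4-methoxy-2H-pyran-2-one; 8 methyl methoxyacetate
Product: 11 (E)-3-[3,5-bis(benzyloxy)-4-methoxyphenyl]-1-(2,4-dihydroxy-3,6-dimethoxyphenyl)prop-2-en-1-one, via lithium enolate of methyl methoxyacetate 9 (not isolated), via ring-opened keto ester dienolate 10 (not isolated)
Conditions: 8 (3.2 equiv), LiN(iPr)2 (3.0 equiv), THF, −78 °C; then 7, −78 to 0 °C; 1 M HCl
Reagents that add atoms: none
Why: Proposed new method: enolate 9 should add to the lactone carbonyl of 7 (future C7) and the tetrahedral alkoxide should collapse by expelling the ring oxygen as a delocalized dienolate, which forms C7–C8 and gives the open chain 10; its central double bond keeps the cis geometry of the ring, so the carbon alpha to the styryl ketone (future C4a) lies next to the ester carbon (future C8a). On warming, this carbon should attack the ester in a 6-(enolexo)-exo-trig Claisen (Dieckmann-type) closure that forms C4a–C8a, and loss of methoxide followed by enolization of the cyclohexenetrione makes ring A aromatic. The closest known reaction types are the carbanion-induced ring transformations of 2-pyranones into benzenes and the base-mediated Claisen cyclization of 3,5,7-triketo esters to acylphloroglucinols; a one-flask lactone opening and Claisen closure with an alkoxyacetate enolate on a 4-methoxy-6-styryl-2-pyranone has not been shown. No stereocenter is formed and the E alkene is not touched. The step needs 1,2-addition in preference to attack at future C5, C4 or C2 of the extended acceptor, which the hard, chelated lithium enolate at −78 °C, the electron release of the ring methoxy group into those positions and the electron-rich aryl group at the styryl terminus should secure. It needs Claisen and not aldol closure, which the methoxy group on C8 secures: an aldol closure through C8 onto the C4 ketone would make that carbon quaternary and could not aromatize, so it stays reversible. It needs the pyranone not to be metallated, which is why 9 is preformed with a slight excess of 8 so that no free amide remains, while the excess enolate supplies the base consumed by 10 and by the phenoxide product. Because the C5 oxygen is already a methyl ether, a single chalcone results, with its one free ortho hydroxyl on C8a.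

Step 6
Reactants: 11 (E)-3-[3,5-bis(benzyloxy)-4-methoxyphenyl]-1-(2,4-dihydroxy-3,6-dimethoxyphenyl)prop-2-en-1-one
Product: 13 2-[3,5-bis(benzyloxy)-4-methoxyphenyl]-7-hydroxy-5,8-dimethoxy-4H-chromen-4-one, via racemic flavanone 12 (not isolated)
Conditions: I2 (10 mol%), DMSO, 120–130 °C
Reagents that add atoms: none
Why: Iodine-catalysed oxidative cyclization of a 2'-hydroxychalcone: the C8a hydroxyl closes ring C by 6-endo-trig oxa-Michael addition to give flavanone 12, which is iodinated at C3 and loses HI, while DMSO reoxidizes HI to I2. Aryl benzyl ethers and a free hydroxyl para to the ketone are tolerated under these conditions, and the C2 centre of 12 is erased.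

Step 7
Reactants: 13 2-[3,5-bis(benzyloxy)-4-methoxyphenyl]-7-hydroxy-5,8-dimethoxy-4H-chromen-4-one
Product: 14 2-(3,5-dihydroxy-4-methoxyphenyl)-7-hydroxy-5,8-dimethoxy-4H-chromen-4-one
Conditions: H2 (1 atm), 10% Pd/C, EtOAc–MeOH, rt
Reagents that add atoms: none
Why: Hydrogenolysis of two aryl benzyl ethers; the C2=C3 bond is part of the vinylogous ester of the 4-pyranone and should not be reduced at 1 atm and room temperature if the reaction is stopped after two equivalents of hydrogen. The three methyl ethers are unaffected.

## Compound list

1 | methyl 3,5-dihydroxy-4-methoxybenzoate | COC(=O)c1cc(O)c(OC)c(O)c1 | starting material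
2 | methyl 3,5-bis(benzyloxy)-4-methoxybenzoate | COC(=O)c1cc(OCc2ccccc2)c(OC)c(OCc2ccccc2)c1 | intermediate
3 | [3,5-bis(benzyloxy)-4-methoxyphenyl]methanol | OCc1cc(OCc2ccccc2)c(OC)c(OCc2ccccc2)c1 | intermediate
4 | 3,5-bis(benzyloxy)-4-methoxybenzaldehyde | O=Cc1cc(OCc2ccccc2)c(OC)c(OCc2ccccc2)c1 | intermediate
5 | 4-methoxy-6-methyl-2H-pyran-2-one | COc1cc(C)oc(=O)c1 | starting material
6 | racemic 6-[2-(3,5-bis(benzyloxy)-4-methoxyphenyl)-2-hydroxyethyl]-4-methoxy-2H-pyran-2-one (aldol adduct, present as its magnesium alkoxide) | COc1cc(CC(O)c2cc(OCc3ccccc3)c(OC)c(OCc3ccccc3)c2)oc(=O)c1 | intermediate (not isolated)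
7 | (E)-6-[2-(3,5-bis(benzyloxy)-4-methoxyphenyl)ethenyl]-4-methoxy-2H-pyran-2-one | COc1cc(/C=C/c2cc(OCc3ccccc3)c(OC)c(OCc3ccccc3)c2)oc(=O)c1 | intermediate
8 | methyl methoxyacetate | COCC(=O)OC | starting material
9 | lithium enolate of methyl methoxyacetate (lithium 1,2-dimethoxyethen-1-olate, chelated geometry with the oxido group cis to the 2-methoxy group) | [Li+].CO/C=C(\[O-])OC | intermediate (not isolated)
10 | methyl (4E,6Z,8E)-9-[3,5-bis(benzyloxy)-4-methoxyphenyl]-7-hydroxy-2,5-dimethoxy-3-oxonona-4,6,8-trienoate (racemic at C2 of the chain, present as its lithium enolates) | COC(=O)C(OC)C(=O)/C=C(OC)\C=C(O)\C=C\c1cc(OCc2ccccc2)c(OC)c(OCc2ccccc2)c1 | intermediate (not isolated)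
11 | (E)-3-[3,5-bis(benzyloxy)-4-methoxyphenyl]-1-(2,4-dihydroxy-3,6-dimethoxyphenyl)prop-2-en-1-one | COc1cc(O)c(OC)c(O)c1C(=O)/C=C/c1cc(OCc2ccccc2)c(OC)c(OCc2ccccc2)c1 | intermediate
12 | racemic 2-[3,5-bis(benzyloxy)-4-methoxyphenyl]-7-hydroxy-5,8-dimethoxy-2,3-dihydro-4H-chromen-4-one | COc1c(OCc2ccccc2)cc(C2CC(=O)c3c(OC)cc(O)c(OC)c3O2)cc1OCc1ccccc1 | intermediate (not isolated)
13 | 2-[3,5-bis(benzyloxy)-4-methoxyphenyl]-7-hydroxy-5,8-dimethoxy-4H-chromen-4-one | COc1c(OCc2ccccc2)cc(-c2cc(=O)c3c(OC)cc(O)c(OC)c3o2)cc1OCc1ccccc1 | intermediate
14 | 2-(3,5-dihydroxy-4-methoxyphenyl)-7-hydroxy-5,8-dimethoxy-4H-chromen-4-one | COc1c(O)cc(-c2cc(=O)c3c(OC)cc(O)c(OC)c3o2)cc1O | target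

## Step count and risks

Total steps: 7. Longest linear sequence: 7 steps (1, 2, 3, 4, 7, 11, 13, 14); 5 and 8 are purchased and enter in steps 4 and 5.

**Step 5 (key step, proposed new method).** Two processes are most likely to interfere. The first is conjugate attack of the enolate on the extended acceptor (at future C4 or C2, or addition–elimination at future C5 with loss of methoxide) in place of 1,2-addition, because 2-pyranones are ambident electrophiles. The second is stalling after ring opening: chain 10 is deprotonated at C8 between ketone and ester, which masks the ester as an enolate, so the Claisen closure may be slow and work-up may return open-chain material or the pyranone by reversal. The fallback uses known chemistry, sets out from aldehyde 4 and returns at flavone 13. It gives up the ring A construction and adds C8 last.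
- Claisen–Schmidt condensation of 4 with commercial 1-(2,4-dihydroxy-6-methoxyphenyl)ethanone (SMILES CC(=O)c1c(O)cc(O)cc1OC; KOH, EtOH, rt) should give (E)-3-[3,5-bis(benzyloxy)-4-methoxyphenyl]-1-(2,4-dihydroxy-6-methoxyphenyl)prop-2-en-1-one F1.
- Oxidative cyclization as in step 6 (catalytic I2, DMSO, 120–130 °C) should give 2-[3,5-bis(benzyloxy)-4-methoxyphenyl]-7-hydroxy-5-methoxy-4H-chromen-4-one F2.
- Iodination ortho to the 7-hydroxyl with N-iodosuccinimide in DMF should give 2-[3,5-bis(benzyloxy)-4-methoxyphenyl]-7-hydroxy-8-iodo-5-methoxy-4H-chromen-4-one F3. In 5-O-alkylated flavones C8 is the more reactive of the two ortho positions; the position of the iodine would have to be confirmed before going on.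
- Copper-mediated methoxylation (NaOMe, CuBr, DMF–MeOH, 110 °C), as used for ortho-halophenols, should give 13.

**Step 6.** The likely failures are electrophilic iodination of ring A at C6, its only free position and one activated by the C5 and C7 oxygens, and loss of the peri 5-O-methyl group to HI at 130 °C. The fallback avoids iodine, sets out from 11 and returns at 14.
- Selective benzylation of the non-chelated C7 hydroxyl (BnBr, K2CO3, acetone, reflux) should give (E)-1-[4-(benzyloxy)-2-hydroxy-3,6-dimethoxyphenyl]-3-[3,5-bis(benzyloxy)-4-methoxyphenyl]prop-2-en-1-one F4.
- Base-mediated oxa-Michael closure (NaOAc, EtOH, reflux) should give racemic 7-(benzyloxy)-2-[3,5-bis(benzyloxy)-4-methoxyphenyl]-5,8-dimethoxy-2,3-dihydro-4H-chromen-4-one F5.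
- Dehydrogenation with DDQ in dioxane at reflux should give 7-(benzyloxy)-2-[3,5-bis(benzyloxy)-4-methoxyphenyl]-5,8-dimethoxy-4H-chromen-4-one F6.
- Hydrogenolysis of all three benzyl ethers under the conditions of step 7 should give 14.

**Step 4.** The likely failures are methoxide attack on the lactone of 5 or 7 (ring opening and ester exchange) during the long reflux, and incomplete condensation because the electron-rich aldehyde is a weak acceptor and the aldol stage is reversible. The fallback replaces the condensation by an olefination, sets out from 5 and returns at 7.
- Radical bromination of the ring methyl group (N-bromosuccinimide, catalytic azobisisobutyronitrile, PhCF3, reflux) should give 6-(bromomethyl)-4-methoxy-2H-pyran-2-one F7.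
- Michaelis–Arbuzov reaction with P(OEt)3 at 120 °C should give diethyl [(4-methoxy-2-oxo-2H-pyran-6-yl)methyl]phosphonate F8.
- Horner–Wadsworth–Emmons reaction of F8 with 4 (NaH, THF, 0 °C to rt) should give the E alkene 7.

## Further compounds

F1 | step 5 | (E)-3-[3,5-bis(benzyloxy)-4-methoxyphenyl]-1-(2,4-dihydroxy-6-methoxyphenyl)prop-2-en-1-one | COc1cc(O)cc(O)c1C(=O)/C=C/c1cc(OCc2ccccc2)c(OC)c(OCc2ccccc2)c1
F2 | step 5 | 2-[3,5-bis(benzyloxy)-4-methoxyphenyl]-7-hydroxy-5-methoxy-4H-chromen-4-one | COc1c(OCc2ccccc2)cc(-c2cc(=O)c3c(OC)cc(O)cc3o2)cc1OCc1ccccc1
F3 | step 5 | 2-[3,5-bis(benzyloxy)-4-methoxyphenyl]-7-hydroxy-8-iodo-5-methoxy-4H-chromen-4-one | COc1c(OCc2ccccc2)cc(-c2cc(=O)c3c(OC)cc(O)c(I)c3o2)cc1OCc1ccccc1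
F4 | step 6 | (E)-1-[4-(benzyloxy)-2-hydroxy-3,6-dimethoxyphenyl]-3-[3,5-bis(benzyloxy)-4-methoxyphenyl]prop-2-en-1-one | COc1cc(OCc2ccccc2)c(OC)c(O)c1C(=O)/C=C/c1cc(OCc2ccccc2)c(OC)c(OCc2ccccc2)c1
F5 | step 6 | racemic 7-(benzyloxy)-2-[3,5-bis(benzyloxy)-4-methoxyphenyl]-5,8-dimethoxy-2,3-dihydro-4H-chromen-4-one | COc1c(OCc2ccccc2)cc(C2CC(=O)c3c(OC)cc(OCc4ccccc4)c(OC)c3O2)cc1OCc1ccccc1
F6 | step 6 | 7-(benzyloxy)-2-[3,5-bis(benzyloxy)-4-methoxyphenyl]-5,8-dimethoxy-4H-chromen-4-one | COc1c(OCc2ccccc2)cc(-c2cc(=O)c3c(OC)cc(OCc4ccccc4)c(OC)c3o2)cc1OCc1ccccc1
F7 | step 4 | 6-(bromomethyl)-4-methoxy-2H-pyran-2-one | COc1cc(CBr)oc(=O)c1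
F8 | step 4 | diethyl [(4-methoxy-2-oxo-2H-pyran-6-yl)methyl]phosphonate | CCOP(=O)(Cc1cc(OC)cc(=O)o1)OCC
A1 | alternative 1 | 7-(benzyloxy)-5-methoxy-2-[4-methoxy-3,5-bis(methoxymethoxy)phenyl]-4H-chromen-4-one | COCOc1cc(-c2cc(=O)c3c(OC)cc(OCc4ccccc4)cc3o2)cc(OCOC)c1OC
A2 | alternative 1 | 5-(benzyloxy)-3-methoxy-2-(trimethylsilyl)phenyl trifluoromethanesulfonate | COc1cc(OCc2ccccc2)cc(OS(=O)(=O)C(F)(F)F)c1[Si](C)(C)C
A3 | alternative 1 | 5-(benzyloxy)-3-methoxy-1,2-didehydrobenzene (aryne) | COC1=CC(OCc2ccccc2)=CC#C1
A4 | alternative 1 | 3-[4-methoxy-3,5-bis(methoxymethoxy)phenyl]prop-2-ynoic acid | COCOc1cc(C#CC(=O)O)cc(OCOC)c1OC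
A5 | alternative 2 | 7-(benzyloxy)-2-[3,5-bis(benzyloxy)-4-methoxyphenyl]-4-(tert-butyldimethylsilyloxy)chromane-5,8-diol (mixture of diastereomers at C2 and C4) | Oc1cc(OCc2ccccc2)c(O)c2c1C(O[Si](C)(C)C(C)(C)C)CC(c1cc(OCc3ccccc3)c(OC)c(OCc3ccccc3)c1)O2
A6 | alternative 2 | 3-(benzyloxy)-4-{2-[3,5-bis(benzyloxy)-4-methoxyphenyl]-4-(tert-butyldimethylsilyloxy)-3,4-dihydro-2H-pyran-6-yl}-4-hydroxycyclobut-2-en-1-one (mixture of diastereomers) | O=C1C=C(OCc2ccccc2)C1(O)C1=CC(O[Si](C)(C)C(C)(C)C)CC(c2cc(OCc3ccccc3)c(OC)c(OCc3ccccc3)c2)O1
A7 | alternative 3 | racemic 2-[3,5-bis(benzyloxy)-4-methoxyphenyl]-7-hydroxy-5,8-dimethoxy-2,3-dihydro-4H-chromen-4-one | COc1c(OCc2ccccc2)cc(C2CC(=O)c3c(OC)cc(O)c(OC)c3O2)cc1OCc1ccccc1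
A8 | alternative 3 | racemic 2-[3,5-bis(benzyloxy)-4-methoxyphenyl]-5-bromo-2,3-dihydro-4H-pyran-4-one | O=C1CC(c2cc(OCc3ccccc3)c(OC)c(OCc3ccccc3)c2)OC=C1Br
A9 | alternative 3 | (3Z)-1,1,4-trimethoxy-3-(trimethylsilyloxy)buta-1,3-diene | CO/C=C(\O[Si](C)(C)C)C=C(OC)OC
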